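**Plan**

- Retrosynthetic cuts: first the two aryl ester bonds at O7 and O4' (late galloylation of a 7,4'-diol whose other hydroxyls are benzylated), then the aryl ether bond O1–C8a of ring C, then C2–C1' (B-ring Grignard on a Weinreb amide) and C3–C4 (glycolate enolate on an A-ring benzylic bromide).
- Enabling feature: O1 joins the stereocentre C2 to the aromatic carbon C8a of ring A. The pyran ring C can therefore be closed at the aryl–oxygen bond while the C2–O and C3–O bonds, and with them both stereocentres, stay untouched.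
- Forward order: A-ring benzylic bromide from 5-bromoresorcinol, then C3–C4, then C2–C1', then the C2 carbinol, then ring C (the only ring that is made), then release of O7/O4', esterification and global hydrogenolysis.
- Stereochemistry: C3 (S) comes from the (R)-4-benzyloxazolidinone in the glycolate alkylation. C2 (R) comes from a chelation-controlled ketone reduction relayed from C3. Both are carried unchanged through the stereoretentive ring closure.

Key step: step 14

Remark: flavan numbering (O1, C2, C3, C4, C4a, C5–C8, C8a; B ring C1'–C6') is used throughout. 3,4,5-Tris(benzyloxy)benzoic acid (perbenzylated gallic acid) and both enantiomers of 4-benzyloxazolidin-2-one are taken as purchased. Zn(BH4)2 is taken as an ethereal stock solution prepared beforehand.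

**Route**

Step 1
Reactants: 1 5-bromobenzene-1,3-diol
Product: 3 2-bromo-4,6-dihydroxybenzaldehyde, via aryliminium chloride 2 (not isolated)
Conditions: POCl3, DMF, MeCN, 0 °C → rt; then H2O, 50 °C
Reagents that add atoms: N,N-dimethylformamide, CN(C)C=O; water, O
Why: Vilsmeier–Haack formylation, in which the chloroiminium ion should attack the carbon para to one hydroxyl and ortho to the other (next to bromine), as is usual for 5-substituted resorcinols, and warm water hydrolyses iminium salt 2 to the aldehyde.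

Step 2
Reactants: 3 2-bromo-4,6-dihydroxybenzaldehyde
Product: 4 2-bromo-6-hydroxy-4-(methoxymethoxy)benzaldehyde
Conditions: MOMCl (1.05 equiv), K2CO3, acetone, 0 °C → rt
Reagents that add atoms: chloromethyl methyl ether, COCCl
Why: Williamson-type O-alkylation, selective because the hydroxyl para to the formyl group is the more acidic and is free, whereas the ortho hydroxyl is tied up in a hydrogen bond to the carbonyl, so one equivalent should cap only the future O7.

Step 3
Reactants: 4 2-bromo-6-hydroxy-4-(methoxymethoxy)benzaldehyde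
Product: 5 2-(benzyloxy)-6-bromo-4-(methoxymethoxy)benzaldehyde
Conditions: BnBr, K2CO3, DMF, 50 °C
Reagents that add atoms: benzyl bromide, BrCc1ccccc1
Why: Williamson etherification of the remaining, chelated phenol (future O5) under more forcing conditions, to which the MOM acetal and the aryl bromide are inert.

Step 4
Reactants: 5 2-(benzyloxy)-6-bromo-4-(methoxymethoxy)benzaldehyde
Product: 6 [2-(benzyloxy)-6-bromo-4-(methoxymethoxy)phenyl]methanol
Conditions: NaBH4, MeOH/THF, 0 °C
Reagents that add atoms: none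
Why: Borohydride reduction of an aryl aldehyde, which leaves the aryl bromide and both ethers alone.

Step 5
Reactants: 6 [2-(benzyloxy)-6-bromo-4-(methoxymethoxy)phenyl]methanol
Product: 7 1-(benzyloxy)-3-bromo-2-(bromomethyl)-5-(methoxymethoxy)benzene
Conditions: CBr4, PPh3, CH2Cl2, 0 °C; crude bromide passed through a short basic alumina pad and used at once
Reagents that add atoms: carbon tetrabromide, BrC(Br)(Br)Br
Why: Appel reaction, which converts the benzylic alcohol into the bromide under neutral conditions without the HBr that would cleave the MOM acetal.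

Step 6
Reactants: 8 2-(benzyloxy)acetic acid; 9 (R)-4-benzyl-1,3-oxazolidin-2-one
Product: 11 (4R)-4-benzyl-3-[(benzyloxy)acetyl]-1,3-oxazolidin-2-one, via mixed pivalic anhydride 10 (not isolated)
Conditions: PivCl, Et3N, THF, −20 °C; then LiCl, 9, −20 °C → rt
Reagents that add atoms: none
Why: N-acylation of the oxazolidinone through the mixed anhydride (LiCl/Et3N protocol), the auxiliary attacking the unhindered glycolyl carbonyl and not the pivaloyl one.

Step 7
Reactants: 11 (4R)-4-benzyl-3-[(benzyloxy)acetyl]-1,3-oxazolidin-2-one; 7 1-(benzyloxy)-3-bromo-2-(bromomethyl)-5-(methoxymethoxy)benzene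
Product: 13 (4R)-4-benzyl-3-{(2S)-2-(benzyloxy)-3-[2-(benzyloxy)-6-bromo-4-(methoxymethoxy)phenyl]propanoyl}-1,3-oxazolidin-2-one, via sodium Z-enolate 12 (not isolated)
Conditions: 11 (1.5 equiv), NaHMDS, THF, −78 °C; then 7, −78 → −45 °C
Reagents that add atoms: none
Why: Evans-type glycolate alkylation, in which the sodium-chelated Z-enolate is alkylated by the reactive benzylic bromide on the face away from the C4 benzyl group of the (R)-auxiliary, which forms C3–C4 and sets C3 as S.

Step 8
Reactants: 13 (4R)-4-benzyl-3-{(2S)-2-(benzyloxy)-3-[2-(benzyloxy)-6-bromo-4-(methoxymethoxy)phenyl]propanoyl}-1,3-oxazolidin-2-one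
Product: 15 (2S)-2-(benzyloxy)-3-[2-(benzyloxy)-6-bromo-4-(methoxymethoxy)phenyl]propanoic acid, via peroxy acid 14 (not isolated)
Conditions: LiOH, H2O2, THF/H2O, 0 °C; then Na2SO3; then 1 M HCl to pH 3, 0 °C
Reagents that add atoms: hydrogen peroxide, OO
Why: Hydroperoxide cleavage of an N-acyloxazolidinone, in which HOO− attacks the exocyclic carbonyl, sulfite reduces peracid 14 to the acid, the α-centre is not enolised and the auxiliary is released intact.

Step 9
Reactants: 15 (2S)-2-(benzyloxy)-3-[2-(benzyloxy)-6-bromo-4-(methoxymethoxy)phenyl]propanoic acid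
Product: 16 (2S)-2-(benzyloxy)-3-[2-(benzyloxy)-6-bromo-4-(methoxymethoxy)phenyl]-N-methoxy-N-methylpropanamide
Conditions: MeNHOMe·HCl, EDC·HCl, HOBt, N-methylmorpholine, CH2Cl2, 0 °C → rt
Reagents that add atoms: N,O-dimethylhydroxylamine hydrochloride, CNOC.Cl
Why: Carbodiimide amide coupling to the Weinreb amide, which should leave the stereocentre intact because an α-alkoxy acid has no oxazolone pathway for racemisation.

Step 10
Reactants: 17 2-(benzyloxy)phenol
Product: 18 2-(benzyloxy)-4-bromophenol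
Conditions: NBS, MeCN, 0 °C
Reagents that add atoms: N-bromosuccinimide, O=C1CCC(=O)N1Br
Why: Electrophilic aromatic bromination, directed para to the free hydroxyl as the stronger donor, which places bromine at the future C1'.

Step 11
Reactants: 18 2-(benzyloxy)-4-bromophenol
Product: 19 2-(benzyloxy)-4-bromo-1-(methoxymethoxy)benzene
Conditions: MOMCl, iPr2NEt, CH2Cl2, 0 °C → rt
Reagents that add atoms: chloromethyl methyl ether, COCCl
Why: MOM ether formation on the only free phenol, which marks the future O4' for later selective release.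

Step 12
Reactants: 19 2-(benzyloxy)-4-bromo-1-(methoxymethoxy)benzene; 16 (2S)-2-(benzyloxy)-3-[2-(benzyloxy)-6-bromo-4-(methoxymethoxy)phenyl]-N-methoxy-N-methylpropanamide
Product: 21 (2S)-2-(benzyloxy)-3-[2-(benzyloxy)-6-bromo-4-(methoxymethoxy)phenyl]-1-[3-(benzyloxy)-4-(methoxymethoxy)phenyl]propan-1-one, via arylmagnesium bromide 20 (not isolated)
Conditions: 19 (1.6 equiv), Mg, THF, 40 °C; then 16, THF, −20 → 0 °C; aq. NH4Cl, 0 °C
Reagents that add atoms: none
Why: Weinreb ketone synthesis, in which the Grignard reagent adds once because the N-methoxy chelate holds the tetrahedral intermediate until the cold, weakly acidic quench, so over-addition and epimerisation of the α-centre should be avoided and the aryl bromide of 16 does not exchange with an aryl Grignard.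

Step 13
Reactants: 21 (2S)-2-(benzyloxy)-3-[2-(benzyloxy)-6-bromo-4-(methoxymethoxy)phenyl]-1-[3-(benzyloxy)-4-(methoxymethoxy)phenyl]propan-1-one
Product: 22 (1R,2S)-2-(benzyloxy)-3-[2-(benzyloxy)-6-bromo-4-(methoxymethoxy)phenyl]-1-[3-(benzyloxy)-4-(methoxymethoxy)phenyl]propan-1-ol
Conditions: Zn(BH4)2, Et2O, −30 → 0 °C; aq. NH4Cl
Reagents that add atoms: none
Why: Chelation-controlled (Cram-chelate) reduction, in which zinc bridges the carbonyl and the α-benzyloxy oxygen and hydride is delivered from the side of the small α-hydrogen, which should give the anti (1R,2S) alcohol and so sets C2 as R.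

Step 14
Reactants: 22 (1R,2S)-2-(benzyloxy)-3-[2-(benzyloxy)-6-bromo-4-(methoxymethoxy)phenyl]-1-[3-(benzyloxy)-4-(methoxymethoxy)phenyl]propan-1-ol
Product: 23 (2R,3S)-3,5-bis(benzyloxy)-2-[3-(benzyloxy)-4-(methoxymethoxy)phenyl]-7-(methoxymethoxy)chromane
Conditions: Pd(OAc)2 (5 mol%), 2-(di-tert-butylphosphino)-1,1'-binaphthyl (6 mol%), Cs2CO3, toluene, 80 °C
Reagents that add atoms: none
Why: Pd(0) carrying the bulky di-tert-butyl biaryl phosphine inserts into the C8a–Br bond, carbonate-assisted exchange of bromide for the C2 alkoxide gives a seven-membered oxapalladacycle, and C(sp2)–O reductive elimination forms O1–C8a. This is the intramolecular Buchwald–Hartwig etherification of a secondary alcohol with an aryl bromide, a reaction established for chromans. Ring C closes as a six-membered ring in an exo sense, the oxygen ending on the ipso carbon of ring A with the three-carbon tether inside the new ring. No stereocentre is created, since neither the C2–O nor the C3–O bond is broken, so the (1R,2S)-anti chain of 22 becomes the 2,3-trans (2R,3S) chroman directly. The step needs reductive elimination to outpace β-hydride elimination of the benzylic alkoxide, which the hindered electron-rich ligand promotes, and it needs a single oxygen nucleophile, which the benzyl ether on O3 and the capped phenols guarantee. Oxidative addition is helped by the bromide lying meta to both ring-A oxygens and ortho only to the tether.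

Step 15
Reactants: 23 (2R,3S)-3,5-bis(benzyloxy)-2-[3-(benzyloxy)-4-(methoxymethoxy)phenyl]-7-(methoxymethoxy)chromane
Product: 24 (2R,3S)-3,5-bis(benzyloxy)-2-[3-(benzyloxy)-4-hydroxyphenyl]chroman-7-ol
Conditions: 2 M aq. HCl, MeOH/THF, 45 °C
Reagents that add atoms: none
Why: Acid-catalysed acetal exchange, in which both aryl MOM ethers pass their methoxymethyl group to methanol while the benzyl ethers and the chroman are stable to dilute acid, so only O7 and O4' are set free.

Step 16
Reactants: 24 (2R,3S)-3,5-bis(benzyloxy)-2-[3-(benzyloxy)-4-hydroxyphenyl]chroman-7-ol; 25 3,4,5-tris(benzyloxy)benzoic acid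
Product: 26 (2R,3S)-3,5-bis(benzyloxy)-2-{3-(benzyloxy)-4-[3,4,5-tris(benzyloxy)benzoyloxy]phenyl}chroman-7-yl 3,4,5-tris(benzyloxy)benzoate
Conditions: 25 (2.4 equiv), DCC, DMAP (cat.), CH2Cl2, 0 °C → rt
Reagents that add atoms: none
Why: Steglich esterification, in which the two phenols at C7 and C4' are the only free hydroxyls and both should be acylated by the DMAP-activated acid at room temperature.

Step 17
Reactants: 26 (2R,3S)-3,5-bis(benzyloxy)-2-{3-(benzyloxy)-4-[3,4,5-tris(benzyloxy)benzoyloxy]phenyl}chroman-7-yl 3,4,5-tris(benzyloxy)benzoate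
Product: 27 catechin 7,4'-di-O-gallate
Conditions: H2 (1 atm), 20% Pd(OH)2/C, THF/EtOAc, rt
Reagents that add atoms: none
Why: Catalytic hydrogenolysis of all nine benzyl ethers in a neutral, non-nucleophilic medium, which should leave the two aryl esters, the ring-C ether and both stereocentres untouched and keep 4'→3' acyl migration low.

**Compound list**

1 | 5-bromobenzene-1,3-diol | Oc1cc(O)cc(Br)c1 | starting material
2 | N-[(2-bromo-4,6-dihydroxyphenyl)methylidene]-N-methylmethanaminium chloride | C[N+](C)=Cc1c(O)cc(O)cc1Br.[Cl-] | intermediate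
3 | 2-bromo-4,6-dihydroxybenzaldehyde | O=Cc1c(O)cc(O)cc1Br | intermediate
4 | 2-bromo-6-hydroxy-4-(methoxymethoxy)benzaldehyde | O=Cc1c(O)cc(OCOC)cc1Br | intermediate
5 | 2-(benzyloxy)-6-bromo-4-(methoxymethoxy)benzaldehyde | O=Cc1c(OCc2ccccc2)cc(OCOC)cc1Br | intermediate
6 | [2-(benzyloxy)-6-bromo-4-(methoxymethoxy)phenyl]methanol | OCc1c(OCc2ccccc2)cc(OCOC)cc1Br | intermediate
7 | 1-(benzyloxy)-3-bromo-2-(bromomethyl)-5-(methoxymethoxy)benzene | BrCc1c(OCc2ccccc2)cc(OCOC)cc1Br | intermediate
8 | 2-(benzyloxy)acetic acid | O=C(O)COCc1ccccc1 | starting material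
9 | (R)-4-benzyl-1,3-oxazolidin-2-one | O=C1N[C@H](Cc2ccccc2)CO1 | starting material
10 | (benzyloxy)acetic pivalic anhydride | CC(C)(C)C(=O)OC(=O)COCc1ccccc1 | intermediate
11 | (4R)-4-benzyl-3-[(benzyloxy)acetyl]-1,3-oxazolidin-2-one | O=C(COCc1ccccc1)N1[C@H](Cc2ccccc2)COC1=O | intermediate
12 | sodium (Z)-enolate of 11 | [Na+].[O-]/C(=C\OCc1ccccc1)N1[C@H](Cc2ccccc2)COC1=O | intermediate
13 | (4R)-4-benzyl-3-{(2S)-2-(benzyloxy)-3-[2-(benzyloxy)-6-bromo-4-(methoxymethoxy)phenyl]propanoyl}-1,3-oxazolidin-2-one | O=C([C@@H](OCc1ccccc1)Cc1c(Br)cc(OCOC)cc1OCc1ccccc1)N1[C@H](Cc2ccccc2)COC1=O | intermediate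
14 | (2S)-2-(benzyloxy)-3-[2-(benzyloxy)-6-bromo-4-(methoxymethoxy)phenyl]propaneperoxoic acid | OOC(=O)[C@@H](OCc1ccccc1)Cc1c(Br)cc(OCOC)cc1OCc1ccccc1 | intermediate
15 | (2S)-2-(benzyloxy)-3-[2-(benzyloxy)-6-bromo-4-(methoxymethoxy)phenyl]propanoic acid | OC(=O)[C@@H](OCc1ccccc1)Cc1c(Br)cc(OCOC)cc1OCc1ccccc1 | intermediate
16 | (2S)-2-(benzyloxy)-3-[2-(benzyloxy)-6-bromo-4-(methoxymethoxy)phenyl]-N-methoxy-N-methylpropanamide | CON(C)C(=O)[C@@H](OCc1ccccc1)Cc1c(Br)cc(OCOC)cc1OCc1ccccc1 | intermediate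
17 | 2-(benzyloxy)phenol | Oc1ccccc1OCc1ccccc1 | starting material
18 | 2-(benzyloxy)-4-bromophenol | Oc1ccc(Br)cc1OCc1ccccc1 | intermediate
19 | 2-(benzyloxy)-4-bromo-1-(methoxymethoxy)benzene | COCOc1ccc(Br)cc1OCc1ccccc1 | intermediate
20 | [3-(benzyloxy)-4-(methoxymethoxy)phenyl]magnesium bromide | COCOc1ccc([Mg]Br)cc1OCc1ccccc1 | intermediate
21 | (2S)-2-(benzyloxy)-3-[2-(benzyloxy)-6-bromo-4-(methoxymethoxy)phenyl]-1-[3-(benzyloxy)-4-(methoxymethoxy)phenyl]propan-1-one | O=C(c1ccc(OCOC)c(OCc2ccccc2)c1)[C@@H](OCc1ccccc1)Cc1c(Br)cc(OCOC)cc1OCc1ccccc1 | intermediate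
22 | (1R,2S)-2-(benzyloxy)-3-[2-(benzyloxy)-6-bromo-4-(methoxymethoxy)phenyl]-1-[3-(benzyloxy)-4-(methoxymethoxy)phenyl]propan-1-ol | O[C@H](c1ccc(OCOC)c(OCc2ccccc2)c1)[C@@H](OCc1ccccc1)Cc1c(Br)cc(OCOC)cc1OCc1ccccc1 | intermediate
23 | (2R,3S)-3,5-bis(benzyloxy)-2-[3-(benzyloxy)-4-(methoxymethoxy)phenyl]-7-(methoxymethoxy)chromane | COCOc1cc(OCc2ccccc2)c2c(c1)O[C@H](c1ccc(OCOC)c(OCc3ccccc3)c1)[C@@H](OCc1ccccc1)C2 | intermediate
24 | (2R,3S)-3,5-bis(benzyloxy)-2-[3-(benzyloxy)-4-hydroxyphenyl]chroman-7-ol | Oc1cc(OCc2ccccc2)c2c(c1)O[C@H](c1ccc(O)c(OCc3ccccc3)c1)[C@@H](OCc1ccccc1)C2 | intermediate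
25 | 3,4,5-tris(benzyloxy)benzoic acid | O=C(O)c1cc(OCc2ccccc2)c(OCc2ccccc2)c(OCc2ccccc2)c1 | starting material
26 | (2R,3S)-3,5-bis(benzyloxy)-2-{3-(benzyloxy)-4-[3,4,5-tris(benzyloxy)benzoyloxy]phenyl}chroman-7-yl 3,4,5-tris(benzyloxy)benzoate | O=C(Oc1cc(OCc2ccccc2)c2c(c1)O[C@H](c1ccc(OC(=O)c3cc(OCc4ccccc4)c(OCc4ccccc4)c(OCc4ccccc4)c3)c(OCc3ccccc3)c1)[C@@H](OCc1ccccc1)C2)c1cc(OCc2ccccc2)c(OCc2ccccc2)c(OCc2ccccc2)c1 | intermediate
27 | catechin 7,4'-di-O-gallate, (2R,3S)-3,5-dihydroxy-2-[3-hydroxy-4-(3,4,5-trihydroxybenzoyloxy)phenyl]chroman-7-yl 3,4,5-trihydroxybenzoate | O=C(Oc1cc(O)c2c(c1)O[C@H](c1ccc(OC(=O)c3cc(O)c(O)c(O)c3)c(O)c1)[C@@H](O)C2)c1cc(O)c(O)c(O)c1 | target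

**Step count**

Total: 17 steps. Longest linear sequence: 14 steps (steps 1–5, 7–9, 12–17).

**Steps most likely to fail**

Step 14. The palladium alkoxide may undergo β-hydride elimination (oxidising the carbinol and reducing the C–Br bond), or alkoxide formation at the hindered secondary alcohol may be too slow.

- Setting out from 22, the bromide would be exchanged for boron with a base too weak to form an alkoxide (B2pin2, Pd(dppf)Cl2, KOAc, dioxane, 85 °C). This gives the pinacol boronate (1R,2S)-2-(benzyloxy)-3-[2-(benzyloxy)-4-(methoxymethoxy)-6-(4,4,5,5-tetramethyl-1,3,2-dioxaborolan-2-yl)phenyl]-1-[3-(benzyloxy)-4-(methoxymethoxy)phenyl]propan-1-ol F1.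
- Sodium perborate in THF/water would oxidise it to the phenol (1R,2S)-2-(benzyloxy)-3-[2-(benzyloxy)-6-hydroxy-4-(methoxymethoxy)phenyl]-1-[3-(benzyloxy)-4-(methoxymethoxy)phenyl]propan-1-ol F2.
- Ring C would then be closed with the polarity reversed. HCl in MeOH/THF (the conditions of step 15) ionises the C2 carbinol to a cation stabilised by the 4'-oxygen, the C8a phenol captures it, and both MOM groups leave in the same operation, so the route is rejoined at 24.
- This closure is not stereospecific. The 2,3-trans isomer should prevail because the phenol adds anti to the C3 benzyloxy group and the trans chroman is the more stable one; the cis isomer would have to be removed by chromatography.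

Step 7. The sodium glycolate enolate may decompose before the doubly ortho-substituted bromide reacts, and the electron-rich benzylic bromide may ionise or self-condense.

- Setting out from aldehyde 5, a Horner–Wadsworth–Emmons olefination with diethyl {2-[(4S)-4-benzyl-2-oxo-1,3-oxazolidin-3-yl]-2-oxoethyl}phosphonate (LiCl, iPr2NEt, MeCN) would give the enoyl imide (4S)-4-benzyl-3-{(2E)-3-[2-(benzyloxy)-6-bromo-4-(methoxymethoxy)phenyl]prop-2-enoyl}-1,3-oxazolidin-2-one F3.
- Conjugate reduction (L-Selectride, THF, −78 °C) would give (4S)-4-benzyl-3-{3-[2-(benzyloxy)-6-bromo-4-(methoxymethoxy)phenyl]propanoyl}-1,3-oxazolidin-2-one F4.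
- Hydroxylation of its sodium enolate with 2-(phenylsulfonyl)-3-phenyloxaziridine (NaHMDS, THF, −78 °C) would give (4S)-4-benzyl-3-{(2S)-3-[2-(benzyloxy)-6-bromo-4-(methoxymethoxy)phenyl]-2-hydroxypropanoyl}-1,3-oxazolidin-2-one F5. Oxygen now enters anti to the C4 benzyl group while the arylmethyl group is the resident substituent, which is why the (S)-auxiliary is needed here.
- Neutral O-benzylation (2-benzyloxy-1-methylpyridinium triflate, MgO, PhCF3, 85 °C) would give (4S)-4-benzyl-3-{(2S)-2-(benzyloxy)-3-[2-(benzyloxy)-6-bromo-4-(methoxymethoxy)phenyl]propanoyl}-1,3-oxazolidin-2-one F6.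
- Hydroperoxide cleavage as in step 8 returns the route at acid 15.

Step 1. Formylation of the unprotected, bromine-deactivated resorcinol may go to the carbon between the two hydroxyls, or stop at O-formylation or low conversion.

- Setting out from 1, double O-methylation (MeI, K2CO3, acetone) would give 1-bromo-3,5-dimethoxybenzene F7.
- Vilsmeier–Haack formylation (POCl3, DMF, 90 °C) would give 2-bromo-4,6-dimethoxybenzaldehyde F8. The regiochemistry is secure here because the position between the two methoxy groups is shielded.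
- Double demethylation with BBr3 (CH2Cl2, −78 °C → rt) rejoins the route at 3.

**Further compounds**

F1 | step 14 | (1R,2S)-2-(benzyloxy)-3-[2-(benzyloxy)-4-(methoxymethoxy)-6-(4,4,5,5-tetramethyl-1,3,2-dioxaborolan-2-yl)phenyl]-1-[3-(benzyloxy)-4-(methoxymethoxy)phenyl]propan-1-ol | O[C@H](c1ccc(OCOC)c(OCc2ccccc2)c1)[C@@H](OCc1ccccc1)Cc1c(B2OC(C)(C)C(C)(C)O2)cc(OCOC)cc1OCc1ccccc1
F2 | step 14 | (1R,2S)-2-(benzyloxy)-3-[2-(benzyloxy)-6-hydroxy-4-(methoxymethoxy)phenyl]-1-[3-(benzyloxy)-4-(methoxymethoxy)phenyl]propan-1-ol | O[C@H](c1ccc(OCOC)c(OCc2ccccc2)c1)[C@@H](OCc1ccccc1)Cc1c(O)cc(OCOC)cc1OCc1ccccc1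
F3 | step 7 | (4S)-4-benzyl-3-{(2E)-3-[2-(benzyloxy)-6-bromo-4-(methoxymethoxy)phenyl]prop-2-enoyl}-1,3-oxazolidin-2-one | O=C(/C=C/c1c(Br)cc(OCOC)cc1OCc1ccccc1)N1[C@@H](Cc2ccccc2)COC1=O
F4 | step 7 | (4S)-4-benzyl-3-{3-[2-(benzyloxy)-6-bromo-4-(methoxymethoxy)phenyl]propanoyl}-1,3-oxazolidin-2-one | O=C(CCc1c(Br)cc(OCOC)cc1OCc1ccccc1)N1[C@@H](Cc2ccccc2)COC1=O
F5 | step 7 | (4S)-4-benzyl-3-{(2S)-3-[2-(benzyloxy)-6-bromo-4-(methoxymethoxy)phenyl]-2-hydroxypropanoyl}-1,3-oxazolidin-2-one | O=C([C@@H](O)Cc1c(Br)cc(OCOC)cc1OCc1ccccc1)N1[C@@H](Cc2ccccc2)COC1=O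
F6 | step 7 | (4S)-4-benzyl-3-{(2S)-2-(benzyloxy)-3-[2-(benzyloxy)-6-bromo-4-(methoxymethoxy)phenyl]propanoyl}-1,3-oxazolidin-2-one | O=C([C@@H](OCc1ccccc1)Cc1c(Br)cc(OCOC)cc1OCc1ccccc1)N1[C@@H](Cc2ccccc2)COC1=O
F7 | step 1 | 1-bromo-3,5-dimethoxybenzene | COc1cc(OC)cc(Br)c1
F8 | step 1 | 2-bromo-4,6-dimethoxybenzaldehyde | COc1cc(OC)c(C=O)c(Br)c1
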